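**Retrosynthetic overview**
1. Basalethanolide A is the ester of the primary hydroxyl of tyrosol with the straight-chain C32 acid. The last operation unmasks the phenol from its acetate.
2. Key disconnection: the C4–C5 CH2–CH2 bond of the acyl chain, formed by a mixed Kolbe electrolysis (anodic decarboxylative radical cross-coupling). Nonacosanoic acid supplies the C28 radical, and the glutaric half-ester of O-acetyltyrosol supplies a C3 radical that already carries the complete ester.
3. Enabling feature: C2–C31 of the acyl chain are an unbranched run of CH2 groups ending in the C32 methyl group. C4 and C5 carry only H and carbon, and the ester carbonyl C1 is separated from C4 by C2 and C3, so both radicals are unstabilised primary alkyl radicals that couple rather than oxidise further. C1–C4 plus the lost CO2 is the symmetrical C5 diacid, and the only ring, the para-disubstituted benzene ring, lies eight atoms from the oxidised carboxylate and is deactivated as its aryl acetate.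
4. The half-ester comes from ring-opening of glutaric anhydride by the primary hydroxyl of 4-(2-hydroxyethyl)phenyl acetate, itself made from tyrosol by phenoxide-selective acetylation.
5. Rings: none is formed. The benzene ring is bought with tyrosol, and the six-membered anhydride ring is opened in step 2.

Key step: step 3

Remark: the target has no stereocentre and no stereogenic double bond, so it is achiral and no stereocontrol is needed; nonacosanoic acid (C29) is taken as a catalogue fatty acid.

**Step 1**
Reactants: 1 tyrosol [4-(2-hydroxyethyl)phenol]
Product: 2 4-(2-hydroxyethyl)phenyl acetate
Conditions: NaOH (1.0 equiv), H2O, 0 °C; then Ac2O (1.05 equiv), 0 °C, short reaction time; immediate extraction (EtOAc) at about pH 6–7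
Reagents that add atoms: acetic anhydride, CC(=O)OC(C)=O
Why: Schotten–Baumann-type chemoselective O-acetylation of a phenoxide in water: one equivalent of hydroxide ionises only the phenol (pKa about 10), the phenoxide should outcompete the neutral primary alcohol and water for acetic anhydride, and the base is consumed as acetate so that the aryl acetate formed is not saponified.

**Step 2**
Reactants: 2 4-(2-hydroxyethyl)phenyl acetate; 3 glutaric anhydride (oxane-2,6-dione)
Product: 4 5-[2-(4-acetoxyphenyl)ethoxy]-5-oxopentanoic acid (glutaric acid mono[2-(4-acetoxyphenyl)ethyl] ester)
Conditions: 3 (1.2 equiv), Et3N (1.5 equiv), DMAP (5 mol %), CH2Cl2, 0 °C to rt; 1 M HCl wash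
Reagents that add atoms: none
Why: DMAP-catalysed alcoholysis of a symmetrical cyclic anhydride by a primary alcohol (ring-opening mono-esterification): either carbonyl gives the same half-ester, the carboxylate product cannot acylate a second alcohol, and the aryl acetate is a far weaker acyl donor than the anhydride and should stay untouched.

**Step 3**
Reactants: 5 nonacosanoic acid (limiting, 1 equiv); 4 5-[2-(4-acetoxyphenyl)ethoxy]-5-oxopentanoic acid (5 equiv)
Product: 8 2-(4-acetoxyphenyl)ethyl dotriacontanoate, via octacosyl radical 6 (not isolated), via 3-[2-(4-acetoxyphenyl)ethoxycarbonyl]propyl radical 7 (not isolated)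
Conditions: smooth Pt anode, Pt cathode, undivided cell, NaOMe (5 mol % of total acid), MeOH–hexane (about 3:1), 45 °C, constant current about 0.2 A cm−2, about 1 F per mol of total acid, stopped while still weakly acidic; silica chromatography
Reagents that add atoms: none
Why: At a smooth platinum anode at high current density the carboxylates of 5 and 4 are each oxidised by one electron and lose CO2, giving the octacosyl radical 6 and the ester-bearing primary radical 7 in the carboxylate-covered anode layer, where radical–radical combination forms the C4–C5 CH2–CH2 bond of 8 while the acid protons are reduced to H2 at the cathode. The closest known reaction type is the mixed (crossed) Kolbe electrolysis of a fatty acid with a dicarboxylic acid half-ester, the classical anodic chain extension of long-chain fatty acids. No ring is closed and no stereocentre is created, so only chemoselectivity and cross-selectivity are at stake. The one-electron radical path, rather than two-electron oxidation to a carbocation (Hofer–Moest path), is secured by the substrate, because both radicals are unbranched primary alkyl radicals with no α-heteroatom, aryl or carbonyl group (the ester carbonyl is γ to the radical carbon of 7). Cross-coupling over homo-coupling is secured statistically by the five-fold excess of the cheap half-ester 4, so that most octacosyl radicals should meet 7, and the polar homodimer (a suberate diester) and the hydrocarbon dimer differ enough in polarity from 8 to be removed on silica. The benzene ring lies eight atoms from the oxidised carboxylate and is deactivated as the aryl acetate (no free phenol or alkoxyarene to be oxidised), the medium stays a weakly acidic RCO2H/RCO2Na buffer so that neither ester should be methanolysed, and warm methanol–hexane should keep the C29 acid and the waxy products in solution and off the anode.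

**Step 4**
Reactants: 8 2-(4-acetoxyphenyl)ethyl dotriacontanoate
Product: 9 Basalethanolide A [2-(4-hydroxyphenyl)ethyl dotriacontanoate]
Conditions: pyrrolidine (3 equiv), THF, rt to 35 °C; aqueous citric acid wash
Reagents that add atoms: none
Why: Chemoselective aminolysis of an aryl ester: the phenoxide leaving group (pKa about 10) makes the aryl acetate far more reactive towards a secondary amine than the alkyl ester (alkoxide leaving group, pKa about 16), so acetyl transfer to pyrrolidine should unmask the phenol and leave the long-chain phenethyl ester intact.

**Compound list**
1 | tyrosol, 4-(2-hydroxyethyl)phenol | OCCc1ccc(O)cc1 | starting material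
2 | 4-(2-hydroxyethyl)phenyl acetate | CC(=O)Oc1ccc(CCO)cc1 | intermediate
3 | glutaric anhydride (oxane-2,6-dione) | O=C1CCCC(=O)O1 | starting material
4 | 5-[2-(4-acetoxyphenyl)ethoxy]-5-oxopentanoic acid | CC(=O)Oc1ccc(CCOC(=O)CCCC(=O)O)cc1 | intermediate
5 | nonacosanoic acid | CCCCCCCCCCCCCCCCCCCCCCCCCCCCC(=O)O | starting material
6 | octacosyl radical (not isolated) | CCCCCCCCCCCCCCCCCCCCCCCCCCC[CH2] | intermediate
7 | 3-[2-(4-acetoxyphenyl)ethoxycarbonyl]propyl radical (not isolated) | [CH2]CCC(=O)OCCc1ccc(OC(C)=O)cc1 | intermediate
8 | 2-(4-acetoxyphenyl)ethyl dotriacontanoate | CCCCCCCCCCCCCCCCCCCCCCCCCCCCCCCC(=O)OCCc1ccc(OC(C)=O)cc1 | intermediate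
9 | Basalethanolide A, 2-(4-hydroxyphenyl)ethyl dotriacontanoate | CCCCCCCCCCCCCCCCCCCCCCCCCCCCCCCC(=O)OCCc1ccc(O)cc1 | target

**Step count and risks**
Total step count: 4. Longest linear sequence: 4 steps (1 → 2 → 4 → 8 → 9).

Steps most likely to fail:

1. Step 3 (mixed Kolbe electrolysis). What may go wrong: statistical homo-coupling and disproportionation of the radicals consuming the limiting acid; over-oxidation to carbocations (ether and alkene formation); passivation of the platinum anode by a film of the sparingly soluble C29 carboxylate and waxy products; anodic attack on the arene. Fallback: radical generation is moved from the anode to a reductive nickel cycle, setting out from 5 and 4. Each acid would be converted with N-hydroxyphthalimide, DIC and catalytic DMAP in CH2Cl2 into its redox-active ester, 1,3-dioxoisoindolin-2-yl nonacosanoate F1 and 1-(1,3-dioxoisoindolin-2-yl) 5-[2-(4-acetoxyphenyl)ethyl] pentanedioate F2. The two esters would then be joined by the nickel-electrocatalytic reductive doubly decarboxylative C(sp3)–C(sp3) cross-coupling (NiCl2·6H2O, terpyridine-type ligand, AgNO3, Mg sacrificial anode, RVC cathode, NMP–THF, rt, F2 in three-fold excess, dilute HCl work-up). No part of the molecule then sees an oxidising potential or a protic nucleophilic solvent. The fallback returns to the route at 8.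

2. Step 4 (selective removal of the aryl acetate). What may go wrong: loss of chemoselectivity between the two esters (competing aminolysis of the phenethyl ester) or incomplete conversion because the waxy substrate stays out of solution. Fallback: the differentiation of two esters is given up, setting out from 8. Both esters would be saponified (LiOH, THF–MeOH–H2O, 50 °C, then HCl) to dotriacontanoic acid F3. F3 would then be esterified with unprotected tyrosol 1 under Mitsunobu conditions (PPh3, DIAD, THF). Only the primary alcohol is activated, and the carboxylic acid (pKa about 5) rather than the phenol (pKa about 10) should serve as the pronucleophile. The fallback returns to the route at 9.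

3. Step 1 (phenol-selective acetylation). What may go wrong: imperfect O-selectivity (acetylation of the aliphatic hydroxyl or double acetylation) and hydrolytic loss of the aryl acetate during the basic phase. Fallback: the order of events is reversed, setting out from 1 and 3. Glutaric anhydride would be opened by tyrosol without base (toluene, 90 °C), where only the aliphatic hydroxyl should react, to give 5-[2-(4-hydroxyphenyl)ethoxy]-5-oxopentanoic acid F4. Its phenoxide would then be acetylated with no competing alcohol present (NaOH 2 equiv, H2O, 0 °C, Ac2O, then HCl). The fallback returns to the route at 4.

**Further compounds**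
F1 | step 3 | 1,3-dioxoisoindolin-2-yl nonacosanoate | CCCCCCCCCCCCCCCCCCCCCCCCCCCCC(=O)ON1C(=O)c2ccccc2C1=O
F2 | step 3 | 1-(1,3-dioxoisoindolin-2-yl) 5-[2-(4-acetoxyphenyl)ethyl] pentanedioate | CC(=O)Oc1ccc(CCOC(=O)CCCC(=O)ON2C(=O)c3ccccc3C2=O)cc1
F3 | step 4 | dotriacontanoic acid | CCCCCCCCCCCCCCCCCCCCCCCCCCCCCCCC(=O)O
F4 | step 1 | 5-[2-(4-hydroxyphenyl)ethoxy]-5-oxopentanoic acid | O=C(O)CCCC(=O)OCCc1ccc(O)cc1
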